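Numbering used throughout: hydrindane C1 (ring C carbinol), C2, C3, C3a, C4 (ring B carbinol), C5, C6 (spiro carbon), C7, C7a; ring A C1′ (= C6), C2′ (C=O), C3′ (C(CH3)(prenyl)), C4′ (enol carbon), C5′ (acyl-bearing), C6′ (C=O).

## Structural features

The target joins three rings: ring A, an enolised 5′-acylcyclohexane-2′,4′,6′-trione, is spiro-linked through C6 to ring B, a cyclohexane that is cis-fused along C3a–C7a to the cyclopentane ring C. Ring B holds the spiro carbon between two methylenes (C5, C7) and a tertiary carbinol at C4; ring C holds a tertiary carbinol at C1. C1, C7a, C3a and C4 are four contiguous stereocentres: H-3a and H-7a are cis, the 1-OH lies on the side of C7, the 4-OH on the side of C3, and both methyl groups lie on the face of the fusion hydrogens. C6 is stereogenic only because its two carbonyl arms differ: C6′ lies on the face of ring B that carries the 4-OH and the C7a–C1 bond, C2′ on the opposite face. C3′ is an isolated quaternary stereocentre, and the side chain carries an (S)-centre α to a carbonyl. Fragile groups are the acidic β,β′-triketone (retro-Claisen, O-alkylation), the two tertiary alcohols (dehydration, addition to the nearby C6′ carbonyl), the prenyl alkene (no hydrogenation, radical or strong-acid step once it is in place) and the epimerisable side-chain centre. The real difficulty is telling the two carbonyl arms of C6 apart and setting C3′, which has no stereocentre near it; the four contiguous centres are comparatively easy once a cis-hydrindane is in hand. The key step exploits two facts: C5–C6–C7 with its two carbonyl arms is the CH2–C(CO2R)2–CH2 unit of a cyclobutane-1,1-diester whose remaining carbon is the future C4, and C7a/C3a are the α/β carbons of a cyclopentenone whose carbonyl is the future C1. An enone–cyclobutene [2+2] photocycloaddition forms C7a–C7 and C3a–C4, and cleavage of the C4–C7 bond then unveils ring B.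

## Logic of the disconnections

22 ⇒ 21. The C3′–CH3 bond is cut. After double deprotonation C3′ is the only carbon nucleophile of 21, so the methyl group can go on without protecting the tertiary alcohols. The cut removes a quaternary stereocentre; the cost is that the forward alkylation occurs far from every stereocentre and must be expected to need a separation.

21 ⇒ 18 + 19. The C5′–acyl bond is cut. The acyl group has to precede the alkylation because it blocks C5′; the cut takes the side-chain stereocentre out as commercial 19. The forward step must deliver the acyl group to carbon without racemising its α-centre.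

18 ⇒ 17. The C2′–C3′ bond of ring A is cut. This reduces ring A to a β-diketone chain and an ester on C6. The forward step needs the γ-carbanion of the diketone to attack a hindered ester on a quaternary carbon.

17 ⇒ 14 + 15. The C6′–C5′ bond is cut and the freed C6′ carboxyl is closed onto O1 as a lactone. This disconnection carries the spiro stereochemistry: in 14 the arm cis to the C7a–C1 bond is a lactone and the other arm is an isopropyl ester, so reactivity decides which arm receives the methyl carbon of 15. The forward step needs the kinetic enolate of 15 and attack at the lactone only.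

14 ⇒ 13. The C4–CH3 bond is cut. The bridged lactone of 13 leaves only one face of the C4 carbonyl open, so the stereocentre is removed at little risk. The organometallic reagent must spare lactone and ester.

13 ⇒ 11. The lactone O1–acyl bond is cut and O1 is silylated. C6 regains two equal esters and stops being a stereocentre. The forward lactonisation can reach only the ester cis to C1 and only in a cis-fused hydrindane, so geometry does the selection.

11 ⇒ 10. C4 and C7 are re-joined. The cyclohexanone becomes a bicyclo[2.2.0]hexan-1-ol, so ring B is now two cyclobutanes. The forward homolytic cleavage must choose the central bond, and no other hydroxyl may be free; hence the silyl cap on the other oxygen.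

10 ⇒ 7. The C–CH3 bond at the future C1 is cut and the silyl groups are adjusted. Adding the methyl group while C4 is still masked as the bridgehead silyl ether saves a ketone protection, and the rigid bicyclo[3.2.0]heptanone directs the reagent. The forward step must cap the new alkoxide in the same flask and later free the bridgehead oxygen selectively.

7 ⇒ 5. A silyloxy group is added next to the future C3a. 7 has no handle for absolute control, and an enone without a stereocentre would give a racemate. A chiral Lewis acid strong enough to control it would also trigger Mukaiyama–Michael addition of the silyl enol ether. The added group comes from a commercial enantiopure enone, directs the cycloaddition and leaves by elimination, at the cost of one step.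

5 ⇒ 3 + 4. The two cyclobutane bonds between the five-membered ring and the diester cyclobutane are cut. This key disconnection leads to a commercial enone and a cyclobutene that holds every ring B carbon. The forward step needs head-to-tail orientation and attack anti to the silyloxy group.

3 ⇒ 2 ⇒ 1. The O–Si bond is cut and the ketal restored, which leads back to commercial 1. The only demand is a soft enolisation that leaves the esters alone.

## Other disconnections considered

Alternative 1: The cut is the C3a–C7a bond of ring C together with the C4–O bond, leaving ring B open at both bonds to the spiro carbon. In the forward step enyne A2 is treated with DTBM-SEGPHOS(AuCl)2 and AgSbF6 in wet dioxane: cationic monovalent gold activates the alkyne, the Z-trisubstituted alkene attacks 5-exo-dig, and water captures the tertiary cation anti, giving A1.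
- In its favour: one catalytic step fixes C3a and the C4 carbinol relative to each other (anti addition across a defined alkene) and, through the chiral bisphosphine, in the absolute sense.
- Against it here: enantioselective gold hydroxycyclisations are best established for malonate- or sulfonamide-tethered enynes, and the propargylic ketal of A2 may ionise under the Lewis-acidic conditions. After A1, ring B still needs two C–C bonds to a carbon bearing two esters, one of them at a neopentyl-type CH2 next to the carbinol, and C7a becomes stereogenic only then.
- Comparison: it is the better plan for C4 (catalyst plus stereospecific addition against a conformational lock) and for the source of absolute configuration (catalytic against a stoichiometric chiral-pool group). It is equal in the ring A endgame. It is worse in step economy (enyne assembly and ring B annulation add roughly four to six steps) and in that its key step delivers neither the spiro carbon nor C7a, whereas the photoadduct holds all ring B carbons.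

Alternative 2: The cuts are C6–C7 and C3a–C7a, so rings B and C fall apart together. Triene A4, reached from (R)-linalool A5 in about four steps, would be heated to about 190 °C so that the diester-bearing diene terminus and the vinyl group combine in an intramolecular Diels–Alder reaction to give A3.
- In its favour: the chiral pool supplies C1 in the correct absolute configuration, both carbocycles and the gem-diester carbon arise in one step, and no photochemical or radical step is needed.
- Against it here: the diene is electron-poor at the bonding terminus and the dienophile unactivated, hence the high temperature. The three-atom tether allows cis and trans fusion and both faces relative to the quaternary carbinol, and 1,5-hydrogen shifts of the dienyl diester can compete. A3 carries C4 only as an alkene carbon, so the carbinol needs a later Markovnikov hydration with its own facial problem.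
- Comparison: on step economy it is the better plan (probably ten to eleven steps), and on the source of absolute configuration as well. The endgame is equal, since the C1 oxygen can lactonise in the same way. The chosen plan is better in predictability: cis fusion is enforced by strain in the bicyclo[3.2.0] adduct and C4 by a bridged lactone, whereas A4 can close through four diastereomeric transition states.

Alternative 3: The cut is the C3a–C4 bond, with a ketone at the future spiro carbon. Norbornenol A7 would be converted with KH and 18-crown-6 into its alkoxide, whose [3,3] shift through a boat transition state breaks the norbornene C1–C2 bond and gives A6.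
- In its favour: a concerted, stereospecific step under mild conditions in which the bicyclic template dictates cis fusion and C1, C7a, C3a and C4 are all defined at once, with both carbinol oxygens already present.
- Against it here: A7 needs a 7,7-disubstituted norbornenone, an endo-selective addition of a geometrically defined alkenyl metal and its own source of enantiopurity. The boat transition state must bond a fully substituted enol-ether terminus. A6 has only a ketone at the future spiro carbon, so two different carbonyl arms must be attached one after the other with a new facial problem, and alkene hydrogenation and debenzylation follow.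
- Comparison: its key step is the better in stereochemical economy (four centres set and kept, against two kept of four), and it is equal in mildness. It is worse at the spiro carbon, which the chosen plan carries with both arms from the first step and differentiates by lactonisation, and in step count (likely eighteen or more).

Key step: step 3

Assumption: the 4-hydroxyl of 14 is taken to stay free; acyl transfer to it would only exchange the δ-lactone for the γ-lactone F7 on the same carbonyl carbon, which reacts identically in step 10.

## Steps

Ladder numbering for 5–10: tricyclo[4.3.0.0(2,5)]nonane with C9 the ketone carbon, C1 its α-carbon, C6 the former β-carbon, C2–C5 the bond shared by the two cyclobutanes, C3 the diester carbon.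

Step 1
Reactants: 1 diisopropyl 3,3-dimethoxycyclobutane-1,1-dicarboxylate
Product: 2 diisopropyl 3-oxocyclobutane-1,1-dicarboxylate
Conditions: 2 M HCl (aq), acetone, rt
Reagents that add atoms: water, O
Why: Acid-catalysed ketal hydrolysis through the oxocarbenium ion; the hindered isopropyl esters are inert at room temperature.

Step 2
Reactants: 2 diisopropyl 3-oxocyclobutane-1,1-dicarboxylate
Product: 3 diisopropyl 3-(trimethylsilyloxy)cyclobut-2-ene-1,1-dicarboxylate
Conditions: TMSOTf, Et3N, CH2Cl2, 0 °C; pentane extraction, used crude
Reagents that add atoms: trimethylsilyl trifluoromethanesulfonate, C[Si](C)(C)OS(=O)(=O)C(F)(F)F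
Why: Soft enolisation of a ketone with a silyl triflate and an amine; the two α-methylenes are equivalent, so one silyl enol ether forms, and the quaternary diester carbon has no acidic hydrogen.

Step 3
Reactants: 3 diisopropyl 3-(trimethylsilyloxy)cyclobut-2-ene-1,1-dicarboxylate; 4 (R)-4-(tert-butyldimethylsilyloxy)cyclopent-2-en-1-one
Product: 5 diisopropyl 7-(tert-butyldimethylsilyloxy)-9-oxo-5-(trimethylsilyloxy)tricyclo[4.3.0.0(2,5)]nonane-3,3-dicarboxylate (cis-anti-cis ladder; 7-silyloxy group trans to C5)
Conditions: hν (350–366 nm, Pyrex), 3 (2 equiv), CH2Cl2, −40 °C
Reagents that add atoms: none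
Why: Excitation of the enone, intersystem crossing and addition of the triplet to the strained, electron-rich enol ether double bond give a triplet 1,4-diradical that closes after spin inversion; this is the classical enone–alkene [2+2] photocycloaddition, known for silyl enol ethers, for cyclobutenes and for 4-silyloxycyclopentenones. The cyclobutane is closed by radical–radical combination within the diradical and not by a polar ring closure, so the only geometric constraint is the cis fusion to the five-membered ring. Head-to-tail orientation is needed (silyloxy carbon C5 to the β-carbon C6, CH carbon C2 to the α-carbon C1): the nucleophilic CH terminus of the enol ether bonds to the α-carbon of the polarised triplet and leaves a tertiary α-silyloxy radical that closes onto the β-carbon. C1 and C6 form cis because a trans-fused bicyclo[3.2.0]heptanone is too strained. Their absolute configuration is set by the silyloxy-bearing stereocentre of 4 (C7 of the adduct), which sits next to the β-carbon and sends the cyclobutene to the opposite face; the minor syn adduct is a diastereomer and is removed by chromatography, so the enantiomeric purity of 4 is carried over. C2 and C5 arise from exo approach of the cyclobutene but are erased in step 7, so exo/endo selectivity costs nothing. Both faces of 3 are equivalent, so the diester carbon raises no stereochemical question, and an excess of 3 at low temperature suppresses enone dimerisation.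

Step 4
Reactants: 5 diisopropyl 7-(tert-butyldimethylsilyloxy)-9-oxo-5-(trimethylsilyloxy)tricyclo[4.3.0.0(2,5)]nonane-3,3-dicarboxylate
Product: 7 diisopropyl 9-oxo-5-(trimethylsilyloxy)tricyclo[4.3.0.0(2,5)]nonane-3,3-dicarboxylate (cis-anti-cis), via cyclopentenone ladder 6 (not isolated)
Conditions: DBU, THF, 0 °C to rt; then 10% Pd/C, H2 (1 atm), same flask, rt
Reagents that add atoms: none
Why: E1cB loss of the β-silyloxy group gives the conjugated enone, whose disubstituted C=C is hydrogenated in preference to the ketone; C1 cannot epimerise because the trans-fused bicycle is prohibitively strained, so the two stereocentres that matter survive and the control element is gone.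

Step 5
Reactants: 7 diisopropyl 9-oxo-5-(trimethylsilyloxy)tricyclo[4.3.0.0(2,5)]nonane-3,3-dicarboxylate
Product: 9 diisopropyl 9-methyl-9-(triethylsilyloxy)-5-(trimethylsilyloxy)tricyclo[4.3.0.0(2,5)]nonane-3,3-dicarboxylate (9-oxygen cis to C2), via dichlorocerium alkoxide 8 (not isolated)
Conditions: MeMgBr, CeCl3, THF, −78 °C; then TESOTf, 2,6-lutidine, −78 to 0 °C
Reagents that add atoms: methylmagnesium bromide, C[Mg]Br; triethylsilyl trifluoromethanesulfonate, CC[Si](CC)(CC)OS(=O)(=O)C(F)(F)F
Why: Organocerium 1,2-addition to an enolisable ketone in the presence of esters; the reagent enters from the exo face of the bicyclo[3.2.0]heptanone (the face of H-1 and H-6), which places the methyl group cis to the fusion hydrogens and the oxygen on the side of C2, as the target requires at C1. Trapping the alkoxide with the silyl triflate keeps this oxygen out of the radical step.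

Step 6
Reactants: 9 diisopropyl 9-methyl-9-(triethylsilyloxy)-5-(trimethylsilyloxy)tricyclo[4.3.0.0(2,5)]nonane-3,3-dicarboxylate
Product: 10 diisopropyl 5-hydroxy-9-methyl-9-(triethylsilyloxy)tricyclo[4.3.0.0(2,5)]nonane-3,3-dicarboxylate
Conditions: citric acid, MeOH, 0 °C
Reagents that add atoms: none
Why: Acid-catalysed methanolysis removes the trimethylsilyl ether much faster than the bulkier tertiary triethylsilyl ether, so only the bridgehead cyclobutanol is set free.

Step 7
Reactants: 10 diisopropyl 5-hydroxy-9-methyl-9-(triethylsilyloxy)tricyclo[4.3.0.0(2,5)]nonane-3,3-dicarboxylate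
Product: 11 diisopropyl cis-1-methyl-4-oxo-1-(triethylsilyloxy)octahydro-1H-indene-6,6-dicarboxylate (1-oxygen cis to C7)
Conditions: [Ir(dF(CF3)ppy)2(5,5′-d(CF3)bpy)]PF6 (2 mol %), 2,4,6-triisopropylbenzenethiol (20 mol %), Bu4P[(MeO)2PO2] (20 mol %), PhCF3, blue LEDs, rt
Reagents that add atoms: none
Why: Photocatalytic proton-coupled electron transfer turns the only free O–H into an alkoxy radical, and β-scission breaks the bond shared by the two cyclobutanes because it alone releases the strain of both rings and leaves a secondary radical, which takes a hydrogen atom from the thiol (redox-neutral ring-opening isomerisation of a tertiary cycloalkanol). The carbinol carbon becomes the C4 ketone and the former cyclobutene CH becomes C7H2, so the two stereocentres lost are the ones not needed.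

Step 8
Reactants: 11 diisopropyl cis-1-methyl-4-oxo-1-(triethylsilyloxy)octahydro-1H-indene-6,6-dicarboxylate
Product: 13 keto δ-lactone isopropyl ester (O1 acylated by the C6 carboxyl cis to the C7a–C1 bond; C4 ketone), via hydroxy keto diester 12 (not isolated)
Conditions: TBAF, THF, 0 °C to rt
Reagents that add atoms: none
Why: Fluoride cleaves the silyl ether, and the alkoxide on the concave face lies 1,3-diaxial to one ester of C6 once ring B takes the chair with C1 axial, so it transesterifies to the six-membered bridged lactone with loss of isopropoxide. Only the ester cis to the C7a–C1 bond can be reached and only a cis-fused hydrindane can lactonise, so the two carbonyl arms of C6 are differentiated and any epimerisation at C3a corrects itself.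

Step 9
Reactants: 13 keto δ-lactone isopropyl ester
Product: 14 hydroxy δ-lactone isopropyl ester (4-methyl; 4-hydroxyl cis to C3)
Conditions: MeMgBr, CeCl3, THF, −78 °C
Reagents that add atoms: methylmagnesium bromide, C[Mg]Br
Why: Organocerium addition to the ketone of a 3-oxabicyclo[3.3.1]nonane: the endo face of C4 is blocked by the lactone bridge, so the methyl group enters exo (the face of H-3a) and the hydroxyl ends axial, cis to C3 and to the lactone carbonyl, as in the target. Lactone and isopropyl ester are inert to the organocerium reagent at −78 °C.

Step 10
Reactants: 14 hydroxy δ-lactone isopropyl ester; 15 6-methylhept-5-en-2-one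
Product: 17 isopropyl 1,4-dihydroxy-1,4-dimethyl-6-(7-methyl-1,3-dioxooct-6-enyl)octahydro-1H-indene-6-carboxylate (diketone arm cis to the 4-hydroxyl), via lithium enolate 16 (not isolated)
Conditions: 15 (3.5 equiv), LiN(iPr)2 (4.5 equiv), THF, −78 °C; then 14, −78 to −20 °C; aq NH4Cl
Reagents that add atoms: none
Why: Crossed Claisen acylation of the kinetic methyl-side lithium enolate by a lactone: the bridged lactone is far more electrophilic than the neopentyl-type isopropyl ester, so the methyl carbon of the ketone becomes C5′ bonded to C6′ and the tertiary alkoxide leaves as the 1-hydroxyl. Excess base takes up the 4-OH proton and deprotonates the β-diketone, which drives the reaction.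

Step 11
Reactants: 17 isopropyl 1,4-dihydroxy-1,4-dimethyl-6-(7-methyl-1,3-dioxooct-6-enyl)octahydro-1H-indene-6-carboxylate
Product: 18 1,4-dihydroxy-1,4-dimethyl-3′-(3-methylbut-2-enyl)spiro[octahydro-1H-indene-6,1′-cyclohexane]-2′,4′,6′-trione
Conditions: LiN(iPr)2 (5 equiv), THF, −78 to 0 °C; then 1 M HCl
Reagents that add atoms: none
Why: Dieckmann-type closure through the β-diketone dianion: the γ-carbanion (C3′) attacks the remaining ester in a 6-exo-trig closure to form C2′–C3′, and deprotonation of the trione makes it irreversible. The spiro configuration was already fixed by which ester sat in the lactone.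

Step 12
Reactants: 18 spiro trione; 19 (S)-2-methylbutanoic acid
Product: 21 5′-[(S)-2-methylbutanoyl] derivative of 18 (enolised triketone; C3′ epimerisable), via enol ester 20 (not isolated)
Conditions: DCC, DMAP (1.5 equiv), CH2Cl2, 0 °C to rt
Reagents that add atoms: none
Why: Carbodiimide esterification of the enol followed by DMAP-mediated O-to-C acyl migration, the standard route to 2-acylcyclohexane-1,3-diones. Migration ends at C5′, the only position that gives a chelated enolised β-triketone, the tertiary alcohols are too hindered to compete, and the mild conditions should preserve the α-centre of the acid.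

Step 13
Reactants: 21 5′-[(S)-2-methylbutanoyl] derivative of 18
Product: 22 target
Conditions: NaOMe (3 equiv), MeI, MeOH, 0 °C to rt; chromatography
Reagents that add atoms: iodomethane, CI
Why: The dianion of the acyl trione (second deprotonation at C3′) is C-methylated at C3′, as in the classical gem-dialkylation of acylphloroglucinols; the acyl-bearing carbon and the tertiary alcohols do not react. C3′ is remote from every stereocentre, so little facial bias is expected and 22 is to be separated from its C3′ epimer.

## Compound list

1 | diisopropyl 3,3-dimethoxycyclobutane-1,1-dicarboxylate | CC(C)OC(=O)C1(C(=O)OC(C)C)CC(OC)(OC)C1 | starting material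
2 | diisopropyl 3-oxocyclobutane-1,1-dicarboxylate | CC(C)OC(=O)C1(C(=O)OC(C)C)CC(=O)C1 | intermediate
3 | diisopropyl 3-(trimethylsilyloxy)cyclobut-2-ene-1,1-dicarboxylate | CC(C)OC(=O)C1(C(=O)OC(C)C)C=C(O[Si](C)(C)C)C1 | intermediate
4 | (R)-4-(tert-butyldimethylsilyloxy)cyclopent-2-en-1-one | O=C1C=C[C@H](O[Si](C)(C)C(C)(C)C)C1 | starting material
5 | diisopropyl 7-(tert-butyldimethylsilyloxy)-9-oxo-5-(trimethylsilyloxy)tricyclo[4.3.0.0(2,5)]nonane-3,3-dicarboxylate, cis-anti-cis, 7-silyloxy trans to C5 | CC(C)OC(=O)C1(C(=O)OC(C)C)[C@H]2[C@H]3[C@H]([C@H](O[Si](C)(C)C(C)(C)C)CC3=O)[C@@]2(O[Si](C)(C)C)C1 | intermediate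
6 | diisopropyl 9-oxo-5-(trimethylsilyloxy)tricyclo[4.3.0.0(2,5)]non-7-ene-3,3-dicarboxylate | CC(C)OC(=O)C1(C(=O)OC(C)C)[C@H]2[C@H]3[C@H](C=CC3=O)[C@@]2(O[Si](C)(C)C)C1 | intermediate (not isolated)
7 | diisopropyl 9-oxo-5-(trimethylsilyloxy)tricyclo[4.3.0.0(2,5)]nonane-3,3-dicarboxylate, cis-anti-cis | CC(C)OC(=O)C1(C(=O)OC(C)C)[C@H]2[C@H]3[C@H](CCC3=O)[C@@]2(O[Si](C)(C)C)C1 | intermediate
8 | dichlorocerium 9-alkoxide of the 9-methyl adduct of 7 | CC(C)OC(=O)C1(C(=O)OC(C)C)[C@H]2[C@H]3[C@H](CC[C@@]3(C)O[Ce](Cl)Cl)[C@@]2(O[Si](C)(C)C)C1 | intermediate (not isolated)
9 | diisopropyl 9-methyl-9-(triethylsilyloxy)-5-(trimethylsilyloxy)tricyclo[4.3.0.0(2,5)]nonane-3,3-dicarboxylate, 9-oxygen cis to C2 | CC(C)OC(=O)C1(C(=O)OC(C)C)[C@H]2[C@H]3[C@H](CC[C@@]3(C)O[Si](CC)(CC)CC)[C@@]2(O[Si](C)(C)C)C1 | intermediate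
10 | diisopropyl 5-hydroxy-9-methyl-9-(triethylsilyloxy)tricyclo[4.3.0.0(2,5)]nonane-3,3-dicarboxylate | CC(C)OC(=O)C1(C(=O)OC(C)C)[C@H]2[C@H]3[C@H](CC[C@@]3(C)O[Si](CC)(CC)CC)[C@@]2(O)C1 | intermediate
11 | diisopropyl cis-1-methyl-4-oxo-1-(triethylsilyloxy)octahydro-1H-indene-6,6-dicarboxylate, 1-oxygen cis to C7 | CC(C)OC(=O)C1(C(=O)OC(C)C)C[C@H]2[C@H](CC[C@@]2(C)O[Si](CC)(CC)CC)C(=O)C1 | intermediate
12 | diisopropyl cis-1-hydroxy-1-methyl-4-oxooctahydro-1H-indene-6,6-dicarboxylate, formed as its alkoxide | CC(C)OC(=O)C1(C(=O)OC(C)C)C[C@H]2[C@H](CC[C@@]2(C)O)C(=O)C1 | intermediate (not isolated)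
13 | keto δ-lactone isopropyl ester (O1 acylated by the C6 carboxyl cis to the C7a–C1 bond; C4 ketone) | CC(C)OC(=O)[C@]12C[C@H]3[C@H](CC[C@@]3(C)OC1=O)C(=O)C2 | intermediate
14 | hydroxy δ-lactone isopropyl ester (4-methyl, 4-hydroxyl cis to C3) | CC(C)OC(=O)[C@]12C[C@H]3[C@H](CC[C@@]3(C)OC1=O)[C@](C)(O)C2 | intermediate
15 | 6-methylhept-5-en-2-one | CC(=O)CCC=C(C)C | starting material
16 | lithium 6-methylhepta-1,5-dien-2-olate | [Li]OC(=C)CCC=C(C)C | intermediate (not isolated)
17 | isopropyl 1,4-dihydroxy-1,4-dimethyl-6-(7-methyl-1,3-dioxooct-6-enyl)octahydro-1H-indene-6-carboxylate | CC(C)OC(=O)[C@@]1(C(=O)CC(=O)CCC=C(C)C)C[C@H]2[C@H](CC[C@@]2(C)O)[C@](C)(O)C1 | intermediate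
18 | 1,4-dihydroxy-1,4-dimethyl-3′-(3-methylbut-2-enyl)spiro[octahydro-1H-indene-6,1′-cyclohexane]-2′,4′,6′-trione (C3′ epimerisable, enolised) | CC(C)=CCC1C(=O)[C@]2(C[C@H]3[C@H](CC[C@@]3(C)O)[C@](C)(O)C2)C(=O)CC1=O | intermediate
19 | (S)-2-methylbutanoic acid | CC[C@H](C)C(=O)O | starting material
20 | 4′-enol (S)-2-methylbutanoate of 18 (one of the possible enol esters) | CC[C@H](C)C(=O)OC1=CC(=O)[C@@]2(C[C@H]3[C@H](CC[C@@]3(C)O)[C@](C)(O)C2)C(=O)C1CC=C(C)C | intermediate (not isolated)
21 | 5′-[(S)-2-methylbutanoyl] derivative of 18 (enolised triketone, C3′ epimerisable) | CC[C@H](C)C(=O)C1=C(O)C(CC=C(C)C)C(=O)[C@]2(C[C@H]3[C@H](CC[C@@]3(C)O)[C@](C)(O)C2)C1=O | intermediate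
22 | target | CC[C@H](C)C(=O)C1=C(O)[C@@](C)(CC=C(C)C)C(=O)[C@]2(C[C@H]3[C@H](CC[C@@]3(C)O)[C@](C)(O)C2)C1=O | target

## Step count and least certain steps

Total: 13 steps. Longest linear sequence: 13 steps (1 to 22); 4, 15 and 19 enter as commercial materials.

Step 3 (key step). Most likely to go wrong: incomplete facial discrimination, because the silyloxy group is the only element that distinguishes the enone faces and the cyclobutene is flat on both sides; head-to-head leakage would add to the loss. Fallback, setting out from 3: irradiation with cyclopent-2-en-1-one under the same conditions would give racemic 7 directly, with no silyloxy group to remove. Preparative chromatography on a chiral stationary phase would separate 7 from its enantiomer, ent-ladder ketone F1, and the route is rejoined at 7.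

Step 5. Most likely to go wrong: incomplete silylation of the hindered concave cerium alkoxide, which would leave a free tertiary cyclopentanol whose own alkoxy radical would open ring C in step 7. Fallback, setting out from 7, in which the ketone is methylated only after the scission:
- citric acid in MeOH gives cyclobutanol ketone F2;
- the conditions of step 7 give hydrindane-1,4-dione F3;
- TMSOCH2CH2OTMS with catalytic TMSOTf at −78 °C ketalises the six-ring ketone selectively to monoketal F4;
- MeMgBr/CeCl3 adds from the convex face to give hydroxy ketal F5;
- aqueous acid gives 12, which catalytic KOtBu in THF lactonises, rejoining the route at 13.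

Step 7. Most likely to go wrong: sluggish activation of the hindered bridgehead O–H (a strong bond in a congested site), so that catalyst decay outruns turnover. Fallback, setting out from 10: hypoiodite fragmentation with PhI(OAc)2 and I2 under visible light generates the same alkoxy radical stoichiometrically and gives 7-iodo ketone F6 (configuration at C7 immaterial). Bu3SnH with AIBN in benzene at 80 °C then removes the iodine and rejoins the route at 11.

Step 8. Most likely to go wrong: the transesterification stalls at the hydroxy ester because isopropoxide reopens the strained lactone, while the open form epimerises at C3a. Fallback, setting out from 11: HF·pyridine gives 12 as an isolated compound. Excess MeMgBr/CeCl3 then adds to the C4 ketone of the chelated 1-alkoxide from the face of H-3a, and the new C4 alkoxide closes onto the cis ester to give γ-lactone diol F7. F7 enters step 10 in place of 14 and rejoins the route at 17.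

Step 13. Most likely to go wrong: poor facial selectivity in the C-methylation, since C3′ is several bonds away from every stereocentre. Fallback, setting out from 14, with the order of the two alkyl groups reversed:
- the kinetic lithium enolate of butan-2-one under the conditions of step 10 gives β-diketone F8;
- the conditions of step 11 give 3′-methyl trione F9;
- the conditions of step 12 give acyl trione F10;
- Pd2(dba)3 with the (R,R)- or (S,S)-DACH-phenyl bisphosphine ligand and prenyl methyl carbonate (Tsuji–Trost allylation) installs the prenyl group and rejoins the route at 22.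

Reversing the order inverts any intrinsic facial preference, and the chiral zerovalent palladium catalyst adds reagent control.

## Further compounds

F1 | step 3 | ent-ladder ketone (enantiomer of 7) | CC(C)OC(=O)C1(C(=O)OC(C)C)[C@@H]2[C@@H]3[C@@H](CCC3=O)[C@]2(O[Si](C)(C)C)C1
F2 | step 5 | diisopropyl 5-hydroxy-9-oxotricyclo[4.3.0.0(2,5)]nonane-3,3-dicarboxylate | CC(C)OC(=O)C1(C(=O)OC(C)C)[C@H]2[C@H]3[C@H](CCC3=O)[C@@]2(O)C1
F3 | step 5 | diisopropyl cis-1,4-dioxooctahydro-1H-indene-6,6-dicarboxylate | CC(C)OC(=O)C1(C(=O)OC(C)C)C[C@H]2[C@H](CCC2=O)C(=O)C1
F4 | step 5 | 4-(ethylene ketal) of F3 | CC(C)OC(=O)C1(C(=O)OC(C)C)C[C@H]2[C@H](CCC2=O)C3(OCCO3)C1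
F5 | step 5 | 1-hydroxy-1-methyl 4-(ethylene ketal), hydroxyl cis to C7 | CC(C)OC(=O)C1(C(=O)OC(C)C)C[C@H]2[C@H](CC[C@@]2(C)O)C3(OCCO3)C1
F6 | step 7 | diisopropyl 7-iodo-1-methyl-4-oxo-1-(triethylsilyloxy)octahydro-1H-indene-6,6-dicarboxylate | CC(C)OC(=O)C1(C(=O)OC(C)C)C(I)[C@H]2[C@H](CC[C@@]2(C)O[Si](CC)(CC)CC)C(=O)C1
F7 | step 8 | γ-lactone diol isopropyl ester (O4 acylated by the C6 carboxyl cis to it; 1-hydroxyl free) | CC(C)OC(=O)[C@]12C[C@H]3[C@H](CC[C@@]3(C)O)[C@](C)(OC1=O)C2
F8 | step 13 | isopropyl 6-(1,3-dioxopentyl)-1,4-dihydroxy-1,4-dimethyloctahydro-1H-indene-6-carboxylate | CC(C)OC(=O)[C@@]1(C(=O)CC(=O)CC)C[C@H]2[C@H](CC[C@@]2(C)O)[C@](C)(O)C1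
F9 | step 13 | 1,4-dihydroxy-1,3′,4-trimethylspiro[octahydro-1H-indene-6,1′-cyclohexane]-2′,4′,6′-trione | CC1C(=O)[C@]2(C[C@H]3[C@H](CC[C@@]3(C)O)[C@](C)(O)C2)C(=O)CC1=O
F10 | step 13 | 5′-[(S)-2-methylbutanoyl] derivative of F9 | CC[C@H](C)C(=O)C1=C(O)C(C)C(=O)[C@]2(C[C@H]3[C@H](CC[C@@]3(C)O)[C@](C)(O)C2)C1=O
A1 | alternative 1 | 1-(benzyloxy)-2-(3,3-dimethoxy-2-methylenecyclopentyl)propan-2-ol | C=C1[C@H](CCC1(OC)OC)[C@](C)(O)COCc2ccccc2
A2 | alternative 1 | benzyl (Z)-6,6-dimethoxy-2-methyloct-2-en-7-ynyl ether | C#CC(OC)(OC)CC/C=C(\COCc1ccccc1)C
A3 | alternative 2 | cis-fused hexahydroindene 1,1-diester with the ring B alkene at the methyl-bearing carbon | COC(=O)C1(C(=O)OC)C[C@H]2[C@H](CC[C@@]2(C)O[Si](C)(C)C(C)(C)C)C(C)=C1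
A4 | alternative 2 | dimethyl 2-[(2E)-6-(tert-butyldimethylsilyloxy)-2,6-dimethylocta-2,7-dienylidene]malonate, (R) at the carbinol carbon | COC(=O)C(C(=O)OC)=C/C(C)=C/CC[C@@](C)(O[Si](C)(C)C(C)(C)C)C=C
A5 | alternative 2 | (R)-linalool | CC(C)=CCC[C@@](C)(O)C=C
A6 | alternative 3 | cis-hexahydroindenone with the ketone at the future spiro carbon | O=C1C[C@H]2[C@H](C=C[C@@]2(C)O[Si](CC)(CC)CC)[C@](C)(OCc3ccccc3)C1
A7 | alternative 3 | 2-endo-[(E)-2-(benzyloxy)prop-1-enyl]-7-methyl-7-(triethylsilyloxy)bicyclo[2.2.1]hept-5-en-2-ol, silyloxy group anti to the ring alkene | O[C@]1(/C=C(\C)OCc2ccccc2)C[C@H]3C=C[C@@H]1[C@@]3(C)O[Si](CC)(CC)CC
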